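(The numbers of this flask were set for the occasion.)

In a one-step world, where E meets X and nothing else, the ledger of E has a single line, G, and it closes at the full charge; that is the zero of our scale, and each entry below is a loss counted from it.

    E + X → G + X, rate k1*[E]*[X]/(1 + ([E]/Km1)) (Km1 = 2.77 mM, k1 = 2310 M⁻¹ s⁻¹)
    E + Z → E.Z (k2 = 0.349 M⁻¹ s⁻¹)
    X + J ⇌ X.J, settled at all times (K3 = 65000 M⁻¹)

E 20 mM; Z 1.00 mM; X 0.01 mol%; J 5.4 µM; time 4.0 d

* the state of affairs at 4.0 d: stopped, and by what, or still going (no working catalyst is left / all of E has reacted / it is still moving)
* amount of G at 4.0 d, in percent of the E charged

- the reaction counts as stopped when no species that holds the E changes by six tenths of a point or more over the second half of the time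
- run time (flask): 4.0 d

We keep the books of this flask in fractions of the E charged. Z is the limiting reagent of the binding step, and each Z takes one E away for good. Z charged over E charged gives 5.00%, and this fraction of the E that Z can bind is the Z toll.

Is the toll paid in full? That is a race between two clocks. With E held at its charge, Z has a half-life of 1.66 min. J holds part of X as X.J, and with J at its charge the free share of X is 74.0%. Since E starts above Km1, the free X starts near its ceiling, and at that ceiling it would get through the charge in 0.586 h. So Z's clock runs far faster than E's, and we book the toll in full.

The remaining entry is G, at 95.0% of the charge. The rate sags below the ceiling as E falls, but 4.0 d is 164 times the ceiling time, X comes out of step 1 unchanged, and X.J stays at balance with X, so we close the books: all of E has reacted.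

The forecast gives all of E has reacted and 95%, with Z “used up almost completely before E runs out”.

The flask ends thus: all of E has reacted, with G at 95.0%. At 4.00 d E.Z in this flask holds 5.00% of the E charged, against a toll of 5.00%, and Z is down to 0.0217% of its own charge. The neighbour flask has 2.5 mM of Z, so its toll is 12.5% and its ledger books 87.5% as G. That neighbour flask holds 87.5% of G at 4.00 d, with 12.5% as E.Z.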